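## The problem

The target is a linear decamer: ten benzene rings, lettered A to J from the 2,4,6-trihydroxyphenyl end, joined only by nine diaryl ether oxygens and carrying 26 free phenolic hydroxyls. Rings B, D, F and H are para-linked (ether oxygens on C1 and C4, hydroxyls on C3 and C5). Rings C, E, G and I are ortho-linked (ether oxygens on C1 and C6, hydroxyls on C3, C4 and C5). Ring J is a 3,4,5-trihydroxyphenyl cap, so the B–C pair recurs four times. There is no stereocentre and no ring to close; the difficulty is regiochemical and lies in making nine C–O bonds between rings that are electron-rich and substituted next to every ether carbon, where copper- or palladium-mediated etherification is weakest. The free polyphenol, with its pyrogallol and phloroglucinol units, is oxidised by air (fastest as a phenoxide) and cannot be chromatographed easily, so the hydroxyls must stay masked until the end and be released without base or oxidant. The enabling feature is that on each of rings A to I two hydroxyls lie ortho or para to the ring carbon that carries the ether oxygen towards ring J: C2 and C6 of ring A flank C1; C3 and C5 of rings B, D, F and H flank C4; C5 (ortho) and C3 (para) of rings C, E, G and I relate to C6. A formyl group at each of these eighteen positions would activate that carbon, as its fluoride, for metal-free substitution by a phenoxide, and would later become the hydroxyl by Baeyer–Villiger oxidation. The remaining eight hydroxyls (C4 of rings A, C, E, G and I, and C3 to C5 of ring J) have no such relation and can be benzyl ethers from the start.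

## Retrosynthesis

**Target 29 back to octadeca-formate 27.** Only O–CHO (eighteen) and O–CH2Ph (eight) bonds are cut; the skeleton is unchanged. Formates fall off by acid-catalysed methanolysis and benzyl ethers by hydrogenolysis, so the polyphenol never meets base or oxidant. The intermediate 28 has on each ring only hydroxyls that are meta to one another, with the carbon between or para to them still etherified, so it has no catechol or hydroquinone pair; these appear only under hydrogen. Methyl ethers were rejected because their removal needs boron halides on a 26-fold scale.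

**Octadeca-formate 27 back to octadeca-aldehyde 26 (key cut).** Eighteen aryl C–O bonds are traced to aryl C–CHO bonds. Buying the oxygens with the monomers would leave nine ether bonds to be made between electron-rich, hindered rings; late C–H oxidation would have no regiocontrol. The formyl group does two jobs: it activates the ether-forming substitution and it is the latent hydroxyl. Compound 26 is an electron-poor, air-stable polyaldehyde that can be purified and analysed at every stage. The forward step asks for aryl migration, not hydride migration, at all eighteen sites.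

**Decamer 26 back to nonamer fluoride 25 and phenol 4.** The bond between C6 of ring I and the oxygen of ring J is cut. Ring J is the only ring that acts purely as a nucleophile, so its three oxygens come as benzyl ethers in 4. C6 of ring I has formyl groups ortho and para, so fluoride displacement needs only carbonate.

**Nonamer fluoride 25 back to ring A monomer 9 and four molecules of dimer phenol 17.** The cuts are at C1 of ring A and at C6 of rings C, E and G; with the fourth unit of 17 supplying rings H and I, one reagent is used four times. This halves the number of operations on the growing chain compared with ring-by-ring growth. The chain is the electrophile, since a nucleophilic chain would need a hydroxyl deprotection after every ring. The incoming phenol must not carry a live fluoride, or the product would add a second unit. In 17 the terminal ring therefore has its aldehydes as dioxolanes, and acid after each coupling (giving 19, 21, 23, then 25) restores the activation.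

**Dimer phenol 17 back to allyl ether 10 and masked phenol 15.** The bond between C4 of the B-type ring and the oxygen of the C-type ring is cut, via allyl ether 16. The B-type ring must be the electrophile, and its para oxygen must be neutral, because a para phenoxide would switch off the fluoride; hence the allyl ether in 10. Allyl is removed by palladium without touching aldehydes, dioxolanes, the benzyl ether or the masked fluoride.

**Monomers.** Fluorides 9 and 10 come from one dialdehyde, 8, made from 4-fluorophenol 5 through silyl ether 6 by two fluorine-directed lithiation/formylation events. Phenol 15 comes from 4-bromo-3-fluorophenol 11 via 12, 13 and 14: the free hydroxyl directs both formyl groups to its ortho positions, and the bromine marks the carbon that later becomes the nucleophilic oxygen. A fluorohydroquinone would present these two oxygens alike. Phenol 4 comes from 3,4,5-trihydroxybenzaldehyde 1 through 2.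

## Roads not taken

**Alternative 1:** Ring A is cut between its ether-bearing carbon and a neighbouring hydroxyl-bearing carbon, giving the methyl 6-aryloxy-3,5-dioxohexanoate A1 on a B–C dimer. In the forward direction, base-mediated Claisen cyclisation (C6 carbanion onto the ester) closes ring A, which enolises to the phloroglucinol A2.
- Merits: the three hydroxyls of ring A arrive at the correct oxidation level under mild base, with no oxidant; on this point it is better than the chosen plan, which must oxidise ring A's two formyl groups where migratory aptitude is lowest.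
- Weak points: it makes one ring of ten and leaves all nine ether bonds to other methods. Triketo esters of this type tend to lactonise to 4-hydroxy-2-pyrones in competition with C-acylation. The free, C-nucleophilic phloroglucinol of A2 must be carried forward or the triketide must be appended to a nonamer.
- Comparison: the chosen plan risks an eighteen-fold oxidation but solves all nine ether bonds with one reaction type.

**Alternative 2:** The ether bonds to rings I and J are traced to aryl ester links of the gallate didepside A3. In the forward direction Ni(cod)2 (zerovalent nickel) with 3,4-bis(dicyclohexylphosphino)thiophene extrudes CO from both esters to give trimer ether A4.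
- Merits: every ring comes from the gallate series with its oxygens in place, ester formation is trivial, and no late oxidation is needed. In oxidation-state economy it is clearly better.
- Weak points: decarbonylative etherification is best established for electron-poor or azine acyl partners. Here the acyl carbons sit on tri- and tetra-alkoxybenzoyl groups flanked by ortho oxygens, at temperatures that strain eight or more benzyl ethers. Nine such extrusions would be needed, and after each block the ester on ring H of A4 must be converted into a phenol before the next depside can be built. The ortho-acyloxy ester in A3 can also migrate between neighbouring oxygens.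
- Comparison: the chosen plan pays with the oxidation step but forms every ether bond without a metal and without re-functionalising the chain end.

**Alternative 3:** Ring C is cut at its C1–C2 bond, back to the 4-[(Z)-2-aryloxyvinyl]-4-hydroxy-2,3-bis(benzyloxy)cyclobutenone A5, itself from a squarate and a vinyl anion. Thermolysis opens the four-membered ring to a vinylketene, and 6π electrocyclisation gives hydroquinone A6.
- Merits: the pentaoxygenated rings, the hardest to buy, are built with full regiocontrol in a reagent-free step; for those four rings it is the more elegant construction.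
- Weak points: it builds four rings of ten. The (Z)-2-aryloxyvinyl anion needed for A5 can lose aryloxide by β-elimination. A6 is an oxidation-prone hydroquinone whose two free hydroxyls must be told apart, and the next ether bond still has to be made at the hindered hydroxyl beside the aryloxy group by a metal-mediated coupling.
- Comparison: the chosen plan leaves no ether bond to a metal-mediated coupling and carries no free hydroquinone; its price is the eighteen-fold oxidation.

Key step: step 18

## Route

Remark on the chemistry: 3,4,5-trihydroxybenzaldehyde, 4-fluorophenol and 4-bromo-3-fluorophenol are assumed to be purchasable. In every ring C1 carries the oxygen on the ring-A side (in ring A, the ether oxygen).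

Ring key for the oligomer names:
- ring A = 4-(benzyloxy)-2,6-diformylphenyl, bonded at C1;
- rings B, D, F, H = 3,5-diformyl-1,4-phenylene (C4–O towards ring J);
- rings C, E, G, I = 4-(benzyloxy)-3,5-diformylphenylene with C1–O towards ring A and C6–O (or C6–F) towards ring J;
- ring J = 3,4,5-tris(benzyloxy)phenyl.

Step 1
Reactants: 1 3,4,5-trihydroxybenzaldehyde
Product: 2 3,4,5-tris(benzyloxy)benzaldehyde
Conditions: BnBr, K2CO3, DMF, 60 °C, argon
Reagents that add atoms: benzyl bromide, BrCc1ccccc1
Why: Williamson ether synthesis on the three phenoxides; the aldehyde is inert and argon protects the pyrogallol anion from air.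

Step 2
Reactants: 2 3,4,5-tris(benzyloxy)benzaldehyde
Product: 4 3,4,5-tris(benzyloxy)phenol, via aryl formate 3 (not isolated)
Conditions: mCPBA, CH2Cl2, rt; then K2CO3 (cat.), MeOH, rt
Reagents that add atoms: 3-chloroperoxybenzoic acid (mCPBA), OOC(=O)c1cccc(Cl)c1
Why: Baeyer–Villiger (Dakin-type) oxidation in which the benzyloxy groups make the aryl group migrate; formate 3 is cleaved by base-catalysed methanolysis in the same flask.

Step 3
Reactants: 5 4-fluorophenol
Product: 6 (4-fluorophenoxy)tri(propan-2-yl)silane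
Conditions: TIPSCl, imidazole, DMF, rt
Reagents that add atoms: chlorotri(propan-2-yl)silane, CC(C)[Si](Cl)(C(C)C)C(C)C
Why: Imidazole-promoted silylation of the phenol; the bulky silyl group blocks lithiation next to oxygen in step 4.

Step 4
Reactants: 6 (4-fluorophenoxy)tri(propan-2-yl)silane
Product: 8 2-fluoro-5-[(triisopropylsilyl)oxy]benzene-1,3-dicarbaldehyde, via lithium hemiaminolate 7 (not isolated)
Conditions: s-BuLi, TMEDA, THF, −78 °C; DMF (1 equiv); s-BuLi, −78 °C; DMF; 1 M HCl, 0 °C
Reagents that add atoms: N,N-dimethylformamide, CN(C)C=O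
Why: Fluorine-directed ortho-lithiation and formylation with DMF, done twice in one flask; the first adduct persists as hemiaminolate 7, an aldehyde protected in situ, while the second lithiation takes the other carbon next to fluorine. At −78 °C the ortho-fluoroaryllithium does not lose LiF.

Step 5
Reactants: 8 2-fluoro-5-[(triisopropylsilyl)oxy]benzene-1,3-dicarbaldehyde
Product: 9 5-(benzyloxy)-2-fluorobenzene-1,3-dicarbaldehyde
Conditions: CsF, BnBr (excess), DMF, 0 °C to rt
Reagents that add atoms: benzyl bromide, BrCc1ccccc1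
Why: Fluoride-induced desilylation with Williamson benzylation in situ; the transient phenoxide is para to its own fluorine and so deactivates it, and excess benzyl bromide traps it before it can attack the product.

Step 6
Reactants: 8 2-fluoro-5-[(triisopropylsilyl)oxy]benzene-1,3-dicarbaldehyde
Product: 10 2-fluoro-5-(prop-2-en-1-yloxy)benzene-1,3-dicarbaldehyde
Conditions: CsF, allyl bromide (excess), DMF, 0 °C to rt
Reagents that add atoms: allyl bromide, C=CCBr
Why: Same desilylation–Williamson alkylation as step 5; the allyl ether keeps the para oxygen neutral and is removable later by palladium.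

Step 7
Reactants: 11 4-bromo-3-fluorophenol
Product: 12 5-bromo-4-fluoro-2-hydroxybenzene-1,3-dicarbaldehyde
Conditions: hexamethylenetetramine, CF3CO2H, reflux; then aq. HCl, 60 °C
Reagents that add atoms: hexamethylenetetramine, C1N2CN3CN1CN(C2)C3; water, O
Why: Duff reaction (double ortho-formylation of a para-blocked phenol); bromine occupies the para position, so both formyl groups enter beside the hydroxyl, one of them between OH and F.

Step 8
Reactants: 12 5-bromo-4-fluoro-2-hydroxybenzene-1,3-dicarbaldehyde
Product: 13 2-(benzyloxy)-5-bromo-4-fluorobenzene-1,3-dicarbaldehyde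
Conditions: BnBr, K2CO3, DMF, rt
Reagents that add atoms: benzyl bromide, BrCc1ccccc1
Why: Williamson ether synthesis; the acidic 2,6-diformylphenoxide is a poor SNAr nucleophile at room temperature, so O-benzylation outruns attack on the activated fluoride.

Step 9
Reactants: 13 2-(benzyloxy)-5-bromo-4-fluorobenzene-1,3-dicarbaldehyde
Product: 14 2,2'-[2-(benzyloxy)-5-bromo-4-fluoro-1,3-phenylene]bis(1,3-dioxolane)
Conditions: ethylene glycol, TsOH (cat.), toluene, reflux, Dean–Stark
Reagents that add atoms: ethane-1,2-diol, OCCO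
Why: Acid-catalysed acetalisation with azeotropic removal of water; the dioxolanes switch off the activation of the C–F bond and shield the aldehydes from hydroxide in step 10.

Step 10
Reactants: 14 2,2'-[2-(benzyloxy)-5-bromo-4-fluoro-1,3-phenylene]bis(1,3-dioxolane)
Product: 15 4-(benzyloxy)-3,5-bis(1,3-dioxolan-2-yl)-2-fluorophenol
Conditions: Pd2(dba)3 (cat.), tBuXPhos (cat.), KOH, 1,4-dioxane/H2O, 100 °C; then NaH2PO4 buffer
Reagents that add atoms: potassium hydroxide, [K+].[OH-]
Why: Palladium-catalysed hydroxylation of an aryl bromide with hydroxide (Buchwald-type C–O coupling); zerovalent palladium inserts only into C–Br, the unactivated C–F bond, dioxolanes and benzyl ether are base-stable, and buffered work-up keeps the acetals.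

Step 11
Reactants: 10 2-fluoro-5-(prop-2-en-1-yloxy)benzene-1,3-dicarbaldehyde; 15 4-(benzyloxy)-3,5-bis(1,3-dioxolan-2-yl)-2-fluorophenol
Product: 16 2-[4-(benzyloxy)-3,5-bis(1,3-dioxolan-2-yl)-2-fluorophenoxy]-5-(prop-2-en-1-yloxy)benzene-1,3-dicarbaldehyde
Conditions: K2CO3, DMF, rt to 40 °C
Reagents that add atoms: none
Why: Nucleophilic aromatic substitution (addition–elimination) at the fluoride flanked by two ortho formyl groups; the fluorine of 15 is inert while its aldehydes are acetals, so the product cannot react a second time.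

Step 12
Reactants: 16 2-[4-(benzyloxy)-3,5-bis(1,3-dioxolan-2-yl)-2-fluorophenoxy]-5-(prop-2-en-1-yloxy)benzene-1,3-dicarbaldehyde
Product: 17 2-[4-(benzyloxy)-3,5-bis(1,3-dioxolan-2-yl)-2-fluorophenoxy]-5-hydroxybenzene-1,3-dicarbaldehyde
Conditions: Pd(PPh3)4 (cat.), morpholine, THF, rt
Reagents that add atoms: none
Why: Palladium-catalysed deallylation (Tsuji–Trost transfer of allyl to morpholine); the electron-poor aryloxide leaves readily from the π-allyl complex, and aldehydes, dioxolanes, benzyl ether and the masked aryl fluoride are untouched.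

Step 13
Reactants: 9 5-(benzyloxy)-2-fluorobenzene-1,3-dicarbaldehyde; 17 2-[4-(benzyloxy)-3,5-bis(1,3-dioxolan-2-yl)-2-fluorophenoxy]-5-hydroxybenzene-1,3-dicarbaldehyde
Product: 19 trimer fluoride A–B–C, 5-(benzyloxy)-2-{4-[4-(benzyloxy)-2-fluoro-3,5-diformylphenoxy]-3,5-diformylphenoxy}benzene-1,3-dicarbaldehyde, via trimer bis-dioxolane 18 (not isolated)
Conditions: K2CO3, DMF, 40 °C; then 2 M HCl, THF, rt
Reagents that add atoms: water, O
Why: SNAr of the phenoxide of 17 at the doubly ortho-activated fluoride of 9, then acid hydrolysis of the two dioxolanes of 18 in the same flask, which arms the new terminal fluoride (formyl ortho and para). 17 cannot self-condense because its own fluoride is masked.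

Step 14
Reactants: 19 trimer fluoride A–B–C; 17 dimer phenol
Product: 21 pentamer fluoride A–B–C–D–E (ten formyl groups, fluorine on C6 of ring E), via pentamer bis-dioxolane 20 (not isolated)
Conditions: K2CO3, DMF, 40 °C; then 2 M HCl, THF, rt
Reagents that add atoms: water, O
Why: Same SNAr and acetal hydrolysis sequence; the fluoride on C6 of ring C is activated by its ortho and para formyl groups.

Step 15
Reactants: 21 pentamer fluoride A–B–C–D–E; 17 dimer phenol
Product: 23 heptamer fluoride A–B–C–D–E–F–G (fourteen formyl groups, fluorine on C6 of ring G), via heptamer bis-dioxolane 22 (not isolated)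
Conditions: K2CO3, DMF, 40 °C; then 2 M HCl, THF, rt
Reagents that add atoms: water, O
Why: Same SNAr and acetal hydrolysis sequence at C6 of ring E.

Step 16
Reactants: 23 heptamer fluoride A–B–C–D–E–F–G; 17 dimer phenol
Product: 25 nonamer fluoride A–B–C–D–E–F–G–H–I (eighteen formyl groups, fluorine on C6 of ring I), via nonamer bis-dioxolane 24 (not isolated)
Conditions: K2CO3, DMF, 40 °C; then 2 M HCl, THF, rt
Reagents that add atoms: water, O
Why: Same SNAr and acetal hydrolysis sequence at C6 of ring G.

Step 17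
Reactants: 25 nonamer fluoride A–B–C–D–E–F–G–H–I; 4 3,4,5-tris(benzyloxy)phenol
Product: 26 octadeca-aldehyde decamer A–J (two formyl groups on each of rings A to I, eight benzyl ethers)
Conditions: K2CO3, DMF, 40 °C, argon
Reagents that add atoms: none
Why: SNAr of the electron-rich phenoxide of 4 at the ortho/para-formyl-activated fluoride of ring I; argon because this phenoxide is oxidisable.

Step 18
Reactants: 26 octadeca-aldehyde decamer A–J
Product: 27 octadeca-formate decamer (formyloxy in place of every formyl group of 26, eight benzyl ethers)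
Conditions: mCPBA (dried, about 36 equiv), CH2Cl2, 0 °C to 40 °C
Reagents that add atoms: 3-chloroperoxybenzoic acid (mCPBA), OOC(=O)c1cccc(Cl)c1
Why: Proposed new method: an eighteen-fold Baeyer–Villiger (Dakin-type) oxidation on one oligo(aryl ether) polyaldehyde, whose closest known reaction type is the mCPBA oxidation of single ortho- or para-alkoxy- and aryloxybenzaldehydes to aryl formates. Each formyl group adds the peracid to give a Criegee adduct, and the aryl carbon then migrates to the peroxide oxygen as 3-chlorobenzoate leaves, so each event makes one aryl C–O bond as a formate ester. No ring closes and no stereocentre forms, so the only selectivity needed is aryl over hydride migration (which would leave a carboxylic acid) at all eighteen sites. The substrate secures it by an oxygen lone pair ortho or para to every formyl-bearing carbon: the benzyloxy oxygen plus an aryloxy oxygen on rings C, E, G and I, and the ether oxygen on C1 of ring A and on C4 of rings B, D, F and H. The reaction should reinforce itself, because every converted site exchanges an acceptor (CHO) for a formyloxy donor and so raises the migratory aptitude of the remaining aryl groups on that ring and, through the shared ether oxygens, on its neighbours. Aryl formates, benzyl ethers and diaryl ethers are inert to mCPBA at this temperature, and with dried peracid no formate is hydrolysed to a phenol that could be over-oxidised. The electron-rich ring J is the one place where ring hydroxylation could occur, which the absence of strong acid and the moderate temperature should prevent.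

Step 19
Reactants: 27 octadeca-formate decamer
Product: 29 target decamer (CNP0255890.0, 26 free hydroxyls), via octadecaphenol octabenzyl ether 28 (not isolated)
Conditions: HCl (cat.), MeOH/THF, argon, rt; then Pd/C, H2 (1 atm), rt
Reagents that add atoms: none
Why: Acid-catalysed transesterification of the aryl formates by methanol, then hydrogenolysis of the eight benzyl ethers over Pd/C; no base or oxidant meets the free polyphenol and the by-products (methyl formate, toluene) are volatile.

## Compound list

1 | 3,4,5-trihydroxybenzaldehyde | O=Cc1cc(O)c(O)c(O)c1 | starting material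
2 | 3,4,5-tris(benzyloxy)benzaldehyde | O=Cc1cc(OCc2ccccc2)c(OCc2ccccc2)c(OCc2ccccc2)c1 | intermediate
3 | 3,4,5-tris(benzyloxy)phenyl formate | O=COc1cc(OCc2ccccc2)c(OCc2ccccc2)c(OCc2ccccc2)c1 | intermediate (not isolated)
4 | 3,4,5-tris(benzyloxy)phenol | Oc1cc(OCc2ccccc2)c(OCc2ccccc2)c(OCc2ccccc2)c1 | intermediate
5 | 4-fluorophenol | Oc1ccc(F)cc1 | starting material
6 | (4-fluorophenoxy)tri(propan-2-yl)silane | CC(C)[Si](Oc1ccc(F)cc1)(C(C)C)C(C)C | intermediate
7 | lithium (dimethylamino){2-fluoro-5-[(triisopropylsilyl)oxy]phenyl}methanolate (racemic) | CN(C)C([O-])c1cc(O[Si](C(C)C)(C(C)C)C(C)C)ccc1F.[Li+] | intermediate (not isolated)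
8 | 2-fluoro-5-[(triisopropylsilyl)oxy]benzene-1,3-dicarbaldehyde | O=Cc1cc(O[Si](C(C)C)(C(C)C)C(C)C)cc(C=O)c1F | intermediate
9 | 5-(benzyloxy)-2-fluorobenzene-1,3-dicarbaldehyde | O=Cc1cc(OCc2ccccc2)cc(C=O)c1F | intermediate
10 | 2-fluoro-5-(prop-2-en-1-yloxy)benzene-1,3-dicarbaldehyde | C=CCOc1cc(C=O)c(F)c(C=O)c1 | intermediate
11 | 4-bromo-3-fluorophenol | Oc1ccc(Br)c(F)c1 | starting material
12 | 5-bromo-4-fluoro-2-hydroxybenzene-1,3-dicarbaldehyde | O=Cc1cc(Br)c(F)c(C=O)c1O | intermediate
13 | 2-(benzyloxy)-5-bromo-4-fluorobenzene-1,3-dicarbaldehyde | O=Cc1cc(Br)c(F)c(C=O)c1OCc1ccccc1 | intermediate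
14 | 2,2'-[2-(benzyloxy)-5-bromo-4-fluoro-1,3-phenylene]bis(1,3-dioxolane) | Brc1cc(C2OCCO2)c(OCc2ccccc2)c(C2OCCO2)c1F | intermediate
15 | 4-(benzyloxy)-3,5-bis(1,3-dioxolan-2-yl)-2-fluorophenol | Oc1cc(C2OCCO2)c(OCc2ccccc2)c(C2OCCO2)c1F | intermediate
16 | 2-[4-(benzyloxy)-3,5-bis(1,3-dioxolan-2-yl)-2-fluorophenoxy]-5-(prop-2-en-1-yloxy)benzene-1,3-dicarbaldehyde | C=CCOc1cc(C=O)c(Oc2cc(C3OCCO3)c(OCc3ccccc3)c(C3OCCO3)c2F)c(C=O)c1 | intermediate
17 | 2-[4-(benzyloxy)-3,5-bis(1,3-dioxolan-2-yl)-2-fluorophenoxy]-5-hydroxybenzene-1,3-dicarbaldehyde | Oc1cc(C=O)c(Oc2cc(C3OCCO3)c(OCc3ccccc3)c(C3OCCO3)c2F)c(C=O)c1 | intermediate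
18 | trimer bis-dioxolane A–B–C (as 19, with both formyl groups of ring C as 1,3-dioxolan-2-yl) | O=Cc1cc(OCc9ccccc9)cc(C=O)c1Oc2cc(C=O)c(Oc3cc(C8OCCO8)c(OCc9ccccc9)c(C8OCCO8)c3F)c(C=O)c2 | intermediate (not isolated)
19 | trimer fluoride A–B–C, 5-(benzyloxy)-2-{4-[4-(benzyloxy)-2-fluoro-3,5-diformylphenoxy]-3,5-diformylphenoxy}benzene-1,3-dicarbaldehyde | O=Cc1cc(OCc9ccccc9)cc(C=O)c1Oc2cc(C=O)c(Oc3cc(C=O)c(OCc9ccccc9)c(C=O)c3F)c(C=O)c2 | intermediate
20 | pentamer bis-dioxolane A–B–C–D–E (as 21, with both formyl groups of ring E as 1,3-dioxolan-2-yl) | O=Cc1cc(OCc9ccccc9)cc(C=O)c1Oc2cc(C=O)c(Oc3cc(C=O)c(OCc9ccccc9)c(C=O)c3Oc3cc(C=O)c(Oc4cc(C8OCCO8)c(OCc9ccccc9)c(C8OCCO8)c4F)c(C=O)c3)c(C=O)c2 | intermediate (not isolated)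
21 | pentamer fluoride A–B–C–D–E (ten formyl groups, fluorine on C6 of ring E) | O=Cc1cc(OCc9ccccc9)cc(C=O)c1Oc2cc(C=O)c(Oc3cc(C=O)c(OCc9ccccc9)c(C=O)c3Oc3cc(C=O)c(Oc4cc(C=O)c(OCc9ccccc9)c(C=O)c4F)c(C=O)c3)c(C=O)c2 | intermediate
22 | heptamer bis-dioxolane A–G (as 23, with both formyl groups of ring G as 1,3-dioxolan-2-yl) | O=Cc1cc(OCc9ccccc9)cc(C=O)c1Oc2cc(C=O)c(Oc3cc(C=O)c(OCc9ccccc9)c(C=O)c3Oc3cc(C=O)c(Oc4cc(C=O)c(OCc9ccccc9)c(C=O)c4Oc4cc(C=O)c(Oc5cc(C8OCCO8)c(OCc9ccccc9)c(C8OCCO8)c5F)c(C=O)c4)c(C=O)c3)c(C=O)c2 | intermediate (not isolated)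
23 | heptamer fluoride A–G (fourteen formyl groups, fluorine on C6 of ring G) | O=Cc1cc(OCc9ccccc9)cc(C=O)c1Oc2cc(C=O)c(Oc3cc(C=O)c(OCc9ccccc9)c(C=O)c3Oc3cc(C=O)c(Oc4cc(C=O)c(OCc9ccccc9)c(C=O)c4Oc4cc(C=O)c(Oc5cc(C=O)c(OCc9ccccc9)c(C=O)c5F)c(C=O)c4)c(C=O)c3)c(C=O)c2 | intermediate
24 | nonamer bis-dioxolane A–I (as 25, with both formyl groups of ring I as 1,3-dioxolan-2-yl) | O=Cc1cc(OCc9ccccc9)cc(C=O)c1Oc2cc(C=O)c(Oc3cc(C=O)c(OCc9ccccc9)c(C=O)c3Oc3cc(C=O)c(Oc4cc(C=O)c(OCc9ccccc9)c(C=O)c4Oc4cc(C=O)c(Oc5cc(C=O)c(OCc9ccccc9)c(C=O)c5Oc5cc(C=O)c(Oc6cc(C8OCCO8)c(OCc9ccccc9)c(C8OCCO8)c6F)c(C=O)c5)c(C=O)c4)c(C=O)c3)c(C=O)c2 | intermediate (not isolated)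
25 | nonamer fluoride A–I (eighteen formyl groups, fluorine on C6 of ring I) | O=Cc1cc(OCc9ccccc9)cc(C=O)c1Oc2cc(C=O)c(Oc3cc(C=O)c(OCc9ccccc9)c(C=O)c3Oc3cc(C=O)c(Oc4cc(C=O)c(OCc9ccccc9)c(C=O)c4Oc4cc(C=O)c(Oc5cc(C=O)c(OCc9ccccc9)c(C=O)c5Oc5cc(C=O)c(Oc6cc(C=O)c(OCc9ccccc9)c(C=O)c6F)c(C=O)c5)c(C=O)c4)c(C=O)c3)c(C=O)c2 | intermediate
26 | octadeca-aldehyde decamer A–J (two formyl groups on each of rings A to I; benzyl ethers on C4 of rings A, C, E, G, I and on C3, C4, C5 of ring J) | O=Cc1cc(OCc9ccccc9)cc(C=O)c1Oc2cc(C=O)c(Oc3cc(C=O)c(OCc9ccccc9)c(C=O)c3Oc3cc(C=O)c(Oc4cc(C=O)c(OCc9ccccc9)c(C=O)c4Oc4cc(C=O)c(Oc5cc(C=O)c(OCc9ccccc9)c(C=O)c5Oc5cc(C=O)c(Oc6cc(C=O)c(OCc9ccccc9)c(C=O)c6Oc6cc(OCc9ccccc9)c(OCc9ccccc9)c(OCc9ccccc9)c6)c(C=O)c5)c(C=O)c4)c(C=O)c3)c(C=O)c2 | intermediate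
27 | octadeca-formate decamer (formyloxy in place of each formyl group of 26) | O=COc1cc(OCc9ccccc9)cc(OC=O)c1Oc2cc(OC=O)c(Oc3cc(OC=O)c(OCc9ccccc9)c(OC=O)c3Oc3cc(OC=O)c(Oc4cc(OC=O)c(OCc9ccccc9)c(OC=O)c4Oc4cc(OC=O)c(Oc5cc(OC=O)c(OCc9ccccc9)c(OC=O)c5Oc5cc(OC=O)c(Oc6cc(OC=O)c(OCc9ccccc9)c(OC=O)c6Oc6cc(OCc9ccccc9)c(OCc9ccccc9)c(OCc9ccccc9)c6)c(OC=O)c5)c(OC=O)c4)c(OC=O)c3)c(OC=O)c2 | intermediate
28 | octadecaphenol octabenzyl ether (hydroxyl in place of each formyloxy group of 27) | Oc1cc(OCc9ccccc9)cc(O)c1Oc2cc(O)c(Oc3cc(O)c(OCc9ccccc9)c(O)c3Oc3cc(O)c(Oc4cc(O)c(OCc9ccccc9)c(O)c4Oc4cc(O)c(Oc5cc(O)c(OCc9ccccc9)c(O)c5Oc5cc(O)c(Oc6cc(O)c(OCc9ccccc9)c(O)c6Oc6cc(OCc9ccccc9)c(OCc9ccccc9)c(OCc9ccccc9)c6)c(O)c5)c(O)c4)c(O)c3)c(O)c2 | intermediate (not isolated)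
29 | CNP0255890.0, the decameric polyphenol with 26 free hydroxyls (achiral) | Oc1cc(O)c(Oc2cc(O)c(Oc3cc(O)c(O)c(O)c3Oc3cc(O)c(Oc4cc(O)c(O)c(O)c4Oc4cc(O)c(Oc5cc(O)c(O)c(O)c5Oc5cc(O)c(Oc6cc(O)c(O)c(O)c6Oc6cc(O)c(O)c(O)c6)c(O)c5)c(O)c4)c(O)c3)c(O)c2)c(O)c1 | target

## Step count and risk

Total: 19 steps. Longest linear sequence: 13 steps (steps 7 to 19, from 4-bromo-3-fluorophenol 11).

**Step 18 (key step, proposed new method).** Hydride migration may compete with aryl migration at the least supported formyl groups, those on rings A, B, D, F and H where only a diaryl ether oxygen sits ortho. A few carboxylic acid sites among eighteen would give a mixture that cannot be separated. Partial hydrolysis of formates followed by over-oxidation of the freed phenols is the second danger. Fallback, from 26 back to 28: remove the hydrogen that can migrate. Methylmagnesium bromide (MeMgBr, THF) converts the eighteen aldehydes into the octadeca(1-hydroxyethyl) decamer F1. MnO2 oxidises these benzylic alcohols to the octadeca-acetyl decamer F2. Baeyer–Villiger oxidation of the aryl methyl ketones with mCPBA and catalytic CF3CO2H, in which aryl always migrates in preference to methyl, gives the octadeca-acetate decamer F3. Acid-catalysed methanolysis of F3 returns to the route at 28, which is hydrogenolysed as in step 19.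

**Step 4.** The second lithiation may be incomplete, s-BuLi may attack the hemiaminolate, or LiF may be lost to an aryne, giving mixtures of mono- and dialdehyde. Fallback, from 6 back to 8, with the aldehyde protected as an isolated acetal: a single lithiation/formylation gives 2-fluoro-5-[(triisopropylsilyl)oxy]benzaldehyde F4; ethylene glycol and TsOH give its dioxolane F5; a second fluorine-directed lithiation and DMF quench give 3-(1,3-dioxolan-2-yl)-2-fluoro-5-[(triisopropylsilyl)oxy]benzaldehyde F6; mild aqueous acid hydrolysis of F6 gives 8.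

**Step 7.** The second formylation, between OH and F on a halogen-deactivated ring, may stall and leave mono-aldehyde and polymeric material. Fallback, from 11 back to 12, by a two-stage change of oxidation level: base-mediated bis-hydroxymethylation with aqueous formaldehyde and NaOH gives 4-bromo-3-fluoro-2,6-bis(hydroxymethyl)phenol F7, whose benzylic alcohols are oxidised with MnO2 to 12.

**Step 16 (and the series 13 to 16).** As the chain grows, coupling may slow, and the phenoxide may begin to exchange into internal formyl-activated ether carbons (trans-etherification), which scrambles the sequence; acetal hydrolysis may also be incomplete on the large substrate. Fallback, a convergent union that removes two operations from the largest electrophile, from 16 and 23 back to 26. Acid hydrolysis of 16 gives the allyl-protected dimer fluoride F8. SNAr of F8 with phenol 4 gives the allyl-protected H–I–J trimer F9. Palladium-catalysed deallylation gives trimer phenol F10, which has no fluoride. SNAr of F10 with heptamer fluoride 23 gives 26 directly.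

**Step 19.** Partially debenzylated material may precipitate and stop the hydrogenolysis, and the free polyphenol may oxidise in air during isolation, with no chromatographic purification available. Fallback, from 27 back to 29, by derivatising for purification: after methanolysis and hydrogenolysis the crude product is acetylated in the same flask (Ac2O, pyridine) to the hexacosa-acetate F11, which is purified on silica. Catalytic NaOMe in MeOH under argon, neutralised with acidic resin, then releases 29.

## Further compounds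

F1 | step 18 | octadeca(1-hydroxyethyl) decamer (26 with each CHO replaced by CH(OH)CH3; mixture of diastereomers) | CC(O)c1cc(OCc9ccccc9)cc(C(C)O)c1Oc2cc(C(C)O)c(Oc3cc(C(C)O)c(OCc9ccccc9)c(C(C)O)c3Oc3cc(C(C)O)c(Oc4cc(C(C)O)c(OCc9ccccc9)c(C(C)O)c4Oc4cc(C(C)O)c(Oc5cc(C(C)O)c(OCc9ccccc9)c(C(C)O)c5Oc5cc(C(C)O)c(Oc6cc(C(C)O)c(OCc9ccccc9)c(C(C)O)c6Oc6cc(OCc9ccccc9)c(OCc9ccccc9)c(OCc9ccccc9)c6)c(C(C)O)c5)c(C(C)O)c4)c(C(C)O)c3)c(C(C)O)c2
F2 | step 18 | octadeca-acetyl decamer (26 with each CHO replaced by COCH3) | CC(=O)c1cc(OCc9ccccc9)cc(C(C)=O)c1Oc2cc(C(C)=O)c(Oc3cc(C(C)=O)c(OCc9ccccc9)c(C(C)=O)c3Oc3cc(C(C)=O)c(Oc4cc(C(C)=O)c(OCc9ccccc9)c(C(C)=O)c4Oc4cc(C(C)=O)c(Oc5cc(C(C)=O)c(OCc9ccccc9)c(C(C)=O)c5Oc5cc(C(C)=O)c(Oc6cc(C(C)=O)c(OCc9ccccc9)c(C(C)=O)c6Oc6cc(OCc9ccccc9)c(OCc9ccccc9)c(OCc9ccccc9)c6)c(C(C)=O)c5)c(C(C)=O)c4)c(C(C)=O)c3)c(C(C)=O)c2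
F3 | step 18 | octadeca-acetate decamer (27 with acetoxy in place of each formyloxy) | CC(=O)Oc1cc(OCc9ccccc9)cc(OC(C)=O)c1Oc2cc(OC(C)=O)c(Oc3cc(OC(C)=O)c(OCc9ccccc9)c(OC(C)=O)c3Oc3cc(OC(C)=O)c(Oc4cc(OC(C)=O)c(OCc9ccccc9)c(OC(C)=O)c4Oc4cc(OC(C)=O)c(Oc5cc(OC(C)=O)c(OCc9ccccc9)c(OC(C)=O)c5Oc5cc(OC(C)=O)c(Oc6cc(OC(C)=O)c(OCc9ccccc9)c(OC(C)=O)c6Oc6cc(OCc9ccccc9)c(OCc9ccccc9)c(OCc9ccccc9)c6)c(OC(C)=O)c5)c(OC(C)=O)c4)c(OC(C)=O)c3)c(OC(C)=O)c2
F4 | step 4 | 2-fluoro-5-[(triisopropylsilyl)oxy]benzaldehyde | O=Cc1cc(O[Si](C(C)C)(C(C)C)C(C)C)ccc1F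
F5 | step 4 | 2-{2-fluoro-5-[(triisopropylsilyl)oxy]phenyl}-1,3-dioxolane | Fc1ccc(O[Si](C(C)C)(C(C)C)C(C)C)cc1C1OCCO1
F6 | step 4 | 3-(1,3-dioxolan-2-yl)-2-fluoro-5-[(triisopropylsilyl)oxy]benzaldehyde | O=Cc1cc(O[Si](C(C)C)(C(C)C)C(C)C)cc(C2OCCO2)c1F
F7 | step 7 | 4-bromo-3-fluoro-2,6-bis(hydroxymethyl)phenol | OCc1cc(Br)c(F)c(CO)c1O
F8 | step 16 | 2-[4-(benzyloxy)-2-fluoro-3,5-diformylphenoxy]-5-(prop-2-en-1-yloxy)benzene-1,3-dicarbaldehyde | C=CCOc1cc(C=O)c(Oc2cc(C=O)c(OCc3ccccc3)c(C=O)c2F)c(C=O)c1
F9 | step 16 | 2-{4-(benzyloxy)-3,5-diformyl-2-[3,4,5-tris(benzyloxy)phenoxy]phenoxy}-5-(prop-2-en-1-yloxy)benzene-1,3-dicarbaldehyde | C=CCOc1cc(C=O)c(Oc2cc(C=O)c(OCc3ccccc3)c(C=O)c2Oc2cc(OCc3ccccc3)c(OCc3ccccc3)c(OCc3ccccc3)c2)c(C=O)c1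
F10 | step 16 | 2-{4-(benzyloxy)-3,5-diformyl-2-[3,4,5-tris(benzyloxy)phenoxy]phenoxy}-5-hydroxybenzene-1,3-dicarbaldehyde | Oc1cc(C=O)c(Oc2cc(C=O)c(OCc3ccccc3)c(C=O)c2Oc2cc(OCc3ccccc3)c(OCc3ccccc3)c(OCc3ccccc3)c2)c(C=O)c1
F11 | step 19 | hexacosa-acetate of 29 (every hydroxyl as acetate) | CC(=O)Oc1cc(OC(C)=O)c(Oc2cc(OC(C)=O)c(Oc3cc(OC(C)=O)c(OC(C)=O)c(OC(C)=O)c3Oc3cc(OC(C)=O)c(Oc4cc(OC(C)=O)c(OC(C)=O)c(OC(C)=O)c4Oc4cc(OC(C)=O)c(Oc5cc(OC(C)=O)c(OC(C)=O)c(OC(C)=O)c5Oc5cc(OC(C)=O)c(Oc6cc(OC(C)=O)c(OC(C)=O)c(OC(C)=O)c6Oc6cc(OC(C)=O)c(OC(C)=O)c(OC(C)=O)c6)c(OC(C)=O)c5)c(OC(C)=O)c4)c(OC(C)=O)c3)c(OC(C)=O)c2)c(OC(C)=O)c1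
A1 | alternative 1 | methyl 6-{3,5-bis(benzyloxy)-4-[3,4,5-tris(benzyloxy)-2-(methoxymethoxy)phenoxy]phenoxy}-3,5-dioxohexanoate | COC(=O)CC(=O)CC(=O)COc1cc(OCc9ccccc9)c(Oc2cc(OCc9ccccc9)c(OCc9ccccc9)c(OCc9ccccc9)c2OCOC)c(OCc9ccccc9)c1
A2 | alternative 1 | 2-{3,5-bis(benzyloxy)-4-[3,4,5-tris(benzyloxy)-2-(methoxymethoxy)phenoxy]phenoxy}benzene-1,3,5-triol | Oc1cc(O)c(Oc2cc(OCc9ccccc9)c(Oc3cc(OCc9ccccc9)c(OCc9ccccc9)c(OCc9ccccc9)c3OCOC)c(OCc9ccccc9)c2)c(O)c1
A3 | alternative 2 | methyl 3,5-bis(benzyloxy)-4-({3,4,5-tris(benzyloxy)-2-[(3,4,5-tris(benzyloxy)benzoyl)oxy]benzoyl}oxy)benzoate | COC(=O)c1cc(OCc9ccccc9)c(OC(=O)c2cc(OCc9ccccc9)c(OCc9ccccc9)c(OCc9ccccc9)c2OC(=O)c2cc(OCc9ccccc9)c(OCc9ccccc9)c(OCc9ccccc9)c2)c(OCc9ccccc9)c1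
A4 | alternative 2 | methyl 3,5-bis(benzyloxy)-4-{3,4,5-tris(benzyloxy)-2-[3,4,5-tris(benzyloxy)phenoxy]phenoxy}benzoate | COC(=O)c1cc(OCc9ccccc9)c(Oc2cc(OCc9ccccc9)c(OCc9ccccc9)c(OCc9ccccc9)c2Oc2cc(OCc9ccccc9)c(OCc9ccccc9)c(OCc9ccccc9)c2)c(OCc9ccccc9)c1
A5 | alternative 3 | 2,3-bis(benzyloxy)-4-hydroxy-4-[(Z)-2-{2,6-bis(benzyloxy)-4-[2,4,6-tris(benzyloxy)phenoxy]phenoxy}ethenyl]cyclobut-2-en-1-one (racemic) | O=C1C(OCc9ccccc9)=C(OCc9ccccc9)C1(O)/C=C\Oc1c(OCc9ccccc9)cc(Oc2c(OCc9ccccc9)cc(OCc9ccccc9)cc2OCc9ccccc9)cc1OCc9ccccc9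
A6 | alternative 3 | 2,3-bis(benzyloxy)-5-{2,6-bis(benzyloxy)-4-[2,4,6-tris(benzyloxy)phenoxy]phenoxy}benzene-1,4-diol | Oc1cc(Oc2c(OCc9ccccc9)cc(Oc3c(OCc9ccccc9)cc(OCc9ccccc9)cc3OCc9ccccc9)cc2OCc9ccccc9)c(O)c(OCc9ccccc9)c1OCc9ccccc9
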